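The synthesis rests on forming two neighbouring bonds of the benzene ring in one flask: C6–C1' to the side chain and C1–CO2H. The key step exploits the contiguous ring array C2(OMe)–C1–C6: an aryne across C1–C6, flanked by the C2 methoxy group, is attacked at C6 by an enantiopure beta-oxido alkyllithium carrying C1'–C13', and the C1 aryllithium that results is carboxylated with CO2; acetic anhydride then caps O-2'. The aryne precursor is a 3-fluoro-5-methoxyphenol whose hydroxyl (the future C4–OH) is masked as a bulky silyl ether, the nucleophile precursor is (2R)-1-chlorotridecan-2-ol made from (R)-epichlorohydrin. Desilylation completes the route.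

Key step: step 3

Remark: atom labels follow the target (ring C1 bears CO2H, C2 OMe, C4 OH, C6 the side chain C1'–C13'). The single stereocentre C2' (R) is bought with (R)-epichlorohydrin, assumed to be of high enantiopurity, and is never a reacting atom.

Step 1
Reactants: 1 3-fluoro-5-methoxyphenol
Product: 2 1-fluoro-3-methoxy-5-(triisopropylsilyloxy)benzene
Conditions: i-Pr3SiCl, imidazole, DMF, rt
Reagents that add atoms: triisopropylsilyl chloride (i-Pr3SiCl), CC(C)[Si](Cl)(C(C)C)C(C)C
Why: Imidazole-promoted O-silylation of the phenol (silyl ether formation) is a standard protection, and the bulky triisopropylsilyl group later screens both ring hydrogens next to this oxygen from lithiation.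

Step 2
Reactants: 3 1-bromodecane, 4 (R)-epichlorohydrin
Product: 6 (2R)-1-chlorotridecan-2-ol, via decylmagnesium bromide 5 (not isolated)
Conditions: Mg, THF, rt; then added to 4, CuI (10 mol %), THF, −60 → −30 °C; aq NH4Cl
Reagents that add atoms: none
Why: CuI-catalysed Grignard opening of the terminal epoxide (SN2 at the unsubstituted epoxide carbon) is faster at low temperature than attack at C–Cl, and since the stereocentre is not a reacting atom and the ranking of its substituents is unchanged, the R configuration of 4 is carried into 6.

Step 3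
Reactants: 2 1-fluoro-3-methoxy-5-(triisopropylsilyloxy)benzene, 6 (2R)-1-chlorotridecan-2-ol, 7 carbon dioxide
Product: 15 2-[(2R)-2-acetoxytridecyl]-6-methoxy-4-(triisopropylsilyloxy)benzoic acid, via lithium chloroalkoxide 8 (not isolated), via beta-oxido alkyllithium 9 (not isolated), via ortho-lithiated fluoroarene 10 (not isolated), via 3-methoxyaryne 11 (not isolated), via aryllithium adduct 12 (not isolated), via dilithium carboxylate alkoxide 13 (not isolated), via lithium acetoxy carboxylate 14 (not isolated)
Conditions: (a) 6 (2.5 equiv), n-BuLi, THF, −78 °C, then LiC10H8 (2 equiv per C–Cl, titrated to the end point), −78 °C; (b) 2, s-BuLi (1.0 equiv), THF, −78 °C; (c) b cannulated into a at −78 °C, then −78 → −50 °C; (d) CO2 gas, −78 °C, then Ar purge; (e) Ac2O, 4-(dimethylamino)pyridine (cat.), −78 → 0 °C; water, then cold 0.5 M aq HCl to pH 3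
Reagents that add atoms: acetic anhydride (Ac2O), CC(=O)OC(C)=O
Why: Proposed new method: s-BuLi removes the ring hydrogen of 2 that lies between F and OMe to give 10, which on warming expels LiF to form the C1–C6 aryne 11; the primary carbanion of 9 (made from 6 by O-deprotonation to 8 and two-electron reduction of the C–Cl bond) adds at C6, the resulting C1 aryllithium 12 is carboxylated by CO2 to 13, and Ac2O acetylates the side-chain alkoxide to 14, with 4-(dimethylamino)pyridine channelling any alkyl carbonate formed under CO2 to the same acetate and any mixed anhydride being hydrolysed on work-up. The closest known reaction types are the carbolithiation of 3-alkoxyarynes generated from ortho-lithiated fluoroarenes with CO2 capture of the new aryllithium, and the reductive lithiation of chlorohydrin alkoxides to beta-oxido alkyllithiums that are trapped by electrophiles at −78 °C; using such a dianion as the aryne partner and running all events in one flask is the untested part. No ring is closed and no stereocentre is formed, because C2' is a carbinol carbon next to, not at, the metallated centre, so its configuration passes from 6 to 15 unchanged. Site selectivity of lithiation should follow from the acidity of the C–H flanked by F and OMe and from the bulky silyl ether, which screens the other two ring hydrogens, while regioselectivity of addition should follow from the inductively withdrawing OMe beside the triple bond, which directs the nucleophile to the remote aryne carbon C6 and places the charge at C1 next to oxygen. Chemoselectivity needs an excess of 9 (so that 10 and 12 do not capture the aryne), exact titration of LiC10H8 (no radical anion left to reduce 2 or 11) and the lowest temperature at which LiF is lost, because 9 eliminates Li2O to 1-tridecene when warmed further.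

Step 4
Reactants: 15 2-[(2R)-2-acetoxytridecyl]-6-methoxy-4-(triisopropylsilyloxy)benzoic acid
Product: 16 2-[(2R)-2-acetoxytridecyl]-4-hydroxy-6-methoxybenzoic acid
Conditions: Bu4NF, AcOH (1:1), THF, 0 °C → rt; pH 4 phosphate buffer work-up
Reagents that add atoms: none
Why: Fluoride-mediated cleavage of the aryl silyl ether (driven by Si–F bond formation) frees the C4 phenol, while the acetic acid buffer keeps phenoxide and fluoride from acting as bases on the secondary acetate, and the stereocentre is not involved.

Compound list
1 | 3-fluoro-5-methoxyphenol | COc1cc(O)cc(F)c1 | starting material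
2 | 1-fluoro-3-methoxy-5-(triisopropylsilyloxy)benzene | COc1cc(F)cc(O[Si](C(C)C)(C(C)C)C(C)C)c1 | intermediate
3 | 1-bromodecane | CCCCCCCCCCBr | starting material
4 | (R)-epichlorohydrin [(2R)-2-(chloromethyl)oxirane] | ClC[C@H]1CO1 | starting material
5 | decylmagnesium bromide | CCCCCCCCCC[Mg]Br | intermediate
6 | (2R)-1-chlorotridecan-2-ol | CCCCCCCCCCC[C@H](CCl)O | intermediate
7 | carbon dioxide | O=C=O | starting material
8 | lithium (2R)-1-chlorotridecan-2-olate | CCCCCCCCCCC[C@H](CCl)O[Li] | intermediate
9 | lithium (2S)-1-lithiotridecan-2-olate (same spatial arrangement as 6; the descriptor changes only because CH2Li ranks below the alkyl chain) | CCCCCCCCCCC[C@H](C[Li])O[Li] | intermediate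
10 | 2-fluoro-6-methoxy-4-(triisopropylsilyloxy)phenyllithium | [Li]c1c(F)cc(O[Si](C(C)C)(C(C)C)C(C)C)cc1OC | intermediate
11 | 1,2-didehydro-3-methoxy-5-(triisopropylsilyloxy)benzene (aryne; the triple bond joins the future C1 and C6) | COC1=CC(O[Si](C(C)C)(C(C)C)C(C)C)=CC#C1 | intermediate
12 | lithium (2R)-1-[2-lithio-3-methoxy-5-(triisopropylsilyloxy)phenyl]tridecan-2-olate | CCCCCCCCCCC[C@H](Cc1cc(O[Si](C(C)C)(C(C)C)C(C)C)cc(OC)c1[Li])O[Li] | intermediate
13 | dilithium 2-[(2R)-2-oxidotridecyl]-6-methoxy-4-(triisopropylsilyloxy)benzoate | CCCCCCCCCCC[C@H](Cc1cc(O[Si](C(C)C)(C(C)C)C(C)C)cc(OC)c1C(=O)O[Li])O[Li] | intermediate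
14 | lithium 2-[(2R)-2-acetoxytridecyl]-6-methoxy-4-(triisopropylsilyloxy)benzoate | CCCCCCCCCCC[C@H](Cc1cc(O[Si](C(C)C)(C(C)C)C(C)C)cc(OC)c1C(=O)O[Li])OC(C)=O | intermediate
15 | 2-[(2R)-2-acetoxytridecyl]-6-methoxy-4-(triisopropylsilyloxy)benzoic acid | CCCCCCCCCCC[C@H](Cc1cc(O[Si](C(C)C)(C(C)C)C(C)C)cc(OC)c1C(=O)O)OC(C)=O | intermediate
16 | 2-[(2R)-2-acetoxytridecyl]-4-hydroxy-6-methoxybenzoic acid | CCCCCCCCCCC[C@H](Cc1cc(O)cc(OC)c1C(=O)O)OC(C)=O | target

Total step count: 4. Longest linear sequence: 3 steps (steps 1, 3, 4, or equally steps 2, 3, 4).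

Steps most likely to fail

1. Step 3 (Proposed new method). The two organolithium partners have different thermal windows. The beta-oxido alkyllithium may eliminate Li2O before the ortho-lithiated fluoroarene has shed LiF. The aryne that does form may also be captured by aryllithiums instead of the dianion, so that carbolithiation stalls or gives biaryls. The fallback uses only known reaction types, sets out from 6 and rejoins the route at 12. Ring closure of 6 with NaOH in aqueous THF (intramolecular Williamson ether synthesis, stereocentre untouched) should give (2R)-2-undecyloxirane F1. Commercial 3-bromo-5-methoxyphenol is silylated as in step 1 to 1-bromo-3-methoxy-5-(triisopropylsilyloxy)benzene F2, which with Mg in THF gives 3-methoxy-5-(triisopropylsilyloxy)phenylmagnesium bromide F3. CuI-catalysed opening of F1 at its CH2 terminus by F3 forms the C6–C1' bond and should give (2R)-1-[3-methoxy-5-(triisopropylsilyloxy)phenyl]tridecan-2-ol F4. Treatment of F4 with n-BuLi (2.2 equiv) and TMEDA in Et2O first gives lithium (2R)-1-[3-methoxy-5-(triisopropylsilyloxy)phenyl]tridecan-2-olate F5. Directed ortho-metalation then follows at the one ring C–H that is flanked by the methoxy group and the alkoxide-bearing side chain and is not screened by the silyl ether, which gives aryllithium 12. CO2, Ac2O and acidification as in step 3 then lead through 13 and 14 to 15.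

2. Step 4. Acyl transfer from O-2' to the liberated phenoxide, or loss of the acetate under the basic ammonium fluoride, would be followed by ring closure of the resulting hydroxy acid to the lactone. The fallback changes the phenol protecting group so that a weakly acidic, phenol-selective cleavage can be used; it sets out from 1 and returns at 16. Silylation of 1 with t-BuMe2SiCl and imidazole gives tert-butyl(3-fluoro-5-methoxyphenoxy)dimethylsilane F6, which is taken through step 3 with 6 and 7 in the same way. The in-flask intermediates are:
- 2-fluoro-6-methoxy-4-(tert-butyldimethylsilyloxy)phenyllithium F7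
- 1,2-didehydro-3-methoxy-5-(tert-butyldimethylsilyloxy)benzene F8
- lithium (2R)-1-[2-lithio-3-methoxy-5-(tert-butyldimethylsilyloxy)phenyl]tridecan-2-olate F9
- dilithium 2-[(2R)-2-oxidotridecyl]-4-(tert-butyldimethylsilyloxy)-6-methoxybenzoate F10
- lithium 2-[(2R)-2-acetoxytridecyl]-4-(tert-butyldimethylsilyloxy)-6-methoxybenzoate F11

Acidification should give 2-[(2R)-2-acetoxytridecyl]-4-(tert-butyldimethylsilyloxy)-6-methoxybenzoic acid F12. The smaller phenolic silyl ether is then cleaved with KHF2 in MeOH at rt, a bifluoride medium in which neither phenoxide nor free fluoride base is present, to give 16. The smaller silyl group screens its neighbouring ring hydrogens less well, so the lithiation site must be confirmed in this series.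

3. Step 2. Magnesium halide may open and re-close the epoxide, exchanging Cl for Br and eroding enantiomeric purity. The product alkoxide may also close to the terminal epoxide and take up a second Grignard reagent. The fallback replaces the Grignard reagent by an acetylide and adds a hydrogenation; it sets out from 4 and returns at 6. 1-Decyne is deprotonated with n-BuLi in THF to dec-1-ynyllithium F13. In the presence of BF3·OEt2 at −78 °C, F13 opens 4 at the epoxide CH2, with no magnesium halide and no warming, and should give (2R)-1-chlorotridec-4-yn-2-ol F14. Hydrogenation of the triple bond with H2 over Pd/C in EtOAc then gives 6 with the stereocentre and the C–Cl bond untouched.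

Further compounds
F1 | step 3 | (2R)-2-undecyloxirane | CCCCCCCCCCC[C@@H]1CO1
F2 | step 3 | 1-bromo-3-methoxy-5-(triisopropylsilyloxy)benzene | COc1cc(Br)cc(O[Si](C(C)C)(C(C)C)C(C)C)c1
F3 | step 3 | 3-methoxy-5-(triisopropylsilyloxy)phenylmagnesium bromide | COc1cc([Mg]Br)cc(O[Si](C(C)C)(C(C)C)C(C)C)c1
F4 | step 3 | (2R)-1-[3-methoxy-5-(triisopropylsilyloxy)phenyl]tridecan-2-ol | CCCCCCCCCCC[C@H](Cc1cc(OC)cc(O[Si](C(C)C)(C(C)C)C(C)C)c1)O
F5 | step 3 | lithium (2R)-1-[3-methoxy-5-(triisopropylsilyloxy)phenyl]tridecan-2-olate | CCCCCCCCCCC[C@H](Cc1cc(OC)cc(O[Si](C(C)C)(C(C)C)C(C)C)c1)O[Li]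
F6 | step 4 | tert-butyl(3-fluoro-5-methoxyphenoxy)dimethylsilane | COc1cc(F)cc(O[Si](C)(C)C(C)(C)C)c1
F7 | step 4 | 2-fluoro-6-methoxy-4-(tert-butyldimethylsilyloxy)phenyllithium | [Li]c1c(F)cc(O[Si](C)(C)C(C)(C)C)cc1OC
F8 | step 4 | 1,2-didehydro-3-methoxy-5-(tert-butyldimethylsilyloxy)benzene | COC1=CC(O[Si](C)(C)C(C)(C)C)=CC#C1
F9 | step 4 | lithium (2R)-1-[2-lithio-3-methoxy-5-(tert-butyldimethylsilyloxy)phenyl]tridecan-2-olate | CCCCCCCCCCC[C@H](Cc1cc(O[Si](C)(C)C(C)(C)C)cc(OC)c1[Li])O[Li]
F10 | step 4 | dilithium 2-[(2R)-2-oxidotridecyl]-4-(tert-butyldimethylsilyloxy)-6-methoxybenzoate | CCCCCCCCCCC[C@H](Cc1cc(O[Si](C)(C)C(C)(C)C)cc(OC)c1C(=O)O[Li])O[Li]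
F11 | step 4 | lithium 2-[(2R)-2-acetoxytridecyl]-4-(tert-butyldimethylsilyloxy)-6-methoxybenzoate | CCCCCCCCCCC[C@H](Cc1cc(O[Si](C)(C)C(C)(C)C)cc(OC)c1C(=O)O[Li])OC(C)=O
F12 | step 4 | 2-[(2R)-2-acetoxytridecyl]-4-(tert-butyldimethylsilyloxy)-6-methoxybenzoic acid | CCCCCCCCCCC[C@H](Cc1cc(O[Si](C)(C)C(C)(C)C)cc(OC)c1C(=O)O)OC(C)=O
F13 | step 2 | dec-1-ynyllithium | CCCCCCCCC#C[Li]
F14 | step 2 | (2R)-1-chlorotridec-4-yn-2-ol | CCCCCCCCC#CC[C@H](CCl)O
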